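The partner cannot be read directly, since the earlier tables give starting material and mono adduct and no column for it, yet you can count what it did.

| flask | starting material | partner | temperature | remark | time |
|---|---|---|---|---|---|
| spring | 5 mM | 15 mM | 20 °C | run made earlier |  |
| winter | 20 mM | 15 mM | 38 °C | run made earlier |  |
| summer | 10 mM | 7.5 mM | 20 °C | run made earlier |  |
| south-east | 10 mM | 15.0 mM | 25 °C |  | 2.0 min |
| north-west | 10 mM | 15.0 mM | 50 °C |  | 2.0 min |

- spring (time / min: mono adduct / %, starting material / %): 0.167: 45, 30; 0.333: 41, 10; 0.667: 33, 11; 1.00: 30, 6; 1.33: 29, 5; 2.00: 28, 9; 2.50: 28, 4
- winter (time / s: mono adduct / %, starting material / %): 10.0: 42, 52; 20.0: 37, 48; 30.0: 35, 46; 40.0: 37, 43; 60.0: 37, 41; 80.0: 35, 35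
- summer (time / min: mono adduct / %, starting material / %): 0.200: 35, 59; 0.667: 39, 53; 1.00: 37, 50; 1.50: 39, 44; 2.50: 39, 44

(scatter of a reading: 1.5 percentage points)

- the numbers in the tables scatter with a standard deviation of 1.5 percentage points
- steps under discussion: starting material + partner -> mono adduct + by-product; partner + mono adduct -> bis adduct + by-product; partner + bis adduct -> triple product + by-product; partner -> decomposed reagent; starting material + by-product -> side product

* the best flask by amount of mono adduct, in percent of the starting material charged; "all alike" if 1.5 percentage points covers them all (south-east / north-west / all alike)
* amount of mono adduct at the end, in percent of the starting material charged, south-east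
* amount of mono adduct at the end, in percent of the starting material charged, north-west

Take a flask in slow motion. In the first instants a partner molecule can add or decay to decomposed reagent, and in the scheme both rates go with c(partner), so I take their ratio to hang on c(starting material) and temperature, not on the partner charged. In the middle, mono adduct competes for partner too, and each bis adduct has cost two partners. Late in the spring run mono adduct reads 28 % and then 28 %.

So count additions: mono adduct once, and whatever is neither mono adduct nor starting material twice, which overcounts any side product. Divided by the partner charged, that share is 54.7 % in spring from its last reading, 73.3 % in summer from its second reading and 72.0 % in winter from its first reading. If the share equals c(starting material)/(c(starting material) + c×), these readings give 4.15 mM and 3.64 mM at 20 °C, averaging 3.89 mM, and 7.78 mM at 38 °C, twice as much. Carrying that growth on at the same factor per degree, measured from the mean temperature of the spring and summer runs, I reckon 4.72 mM for south-east and 12.3 mM for north-west. This c× is the crossing concentration, the c(starting material) at which addition and decay of partner run equally fast, a selectivity factor in concentration units.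

South-east lies above its crossing and by my reckoning delivers 1.02 equivalents; north-west lies below and delivers 0.671. I expect south-east to hold more mono adduct.

The forecast says south-east, with 45 % against 42 %, south-east being “near the mono maximum”.

The flasks give 44.5 % in south-east and 38.5 % in north-west, so south-east is best.

    starting material + partner → mono adduct + by-product (k = 17.0 M⁻¹ s⁻¹, Ea = 43.0 kJ mol⁻¹)
    partner + mono adduct → bis adduct + by-product (k = 11.0 M⁻¹ s⁻¹, Ea = 41.0 kJ mol⁻¹)
    partner + bis adduct → triple product + by-product (k = 0.370 M⁻¹ s⁻¹, Ea = 59.0 kJ mol⁻¹)
    partner → decomposed reagent (k = 0.0600 s⁻¹, Ea = 88.0 kJ mol⁻¹)
    starting material + by-product → side product (k = 0.300 M⁻¹ s⁻¹, Ea = 44.0 kJ mol⁻¹)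
    (constants at 25 °C)

At 0.00781 min in north-west, partner's half-life by decay is 0.74 s, far shorter than the 0.12 min by the step to bis adduct, and the flask ends with 9.32 mM of decomposed reagent, where the crossing gave 8.29 mM. In the neighbour like north-west but charged with 25 mM of starting material, the same crossing gives 4.96 mM, and that flask holds 5.76 mM.

The data were computed with constants of no real substance; scatter was added.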